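**Retrosynthetic overview**
- The plan rests on rings A and B of the labdane: a trans-fused decalin (C1–C10) with quaternary C4 (axial C19, the carboxyl carbon) and C10, an equatorial chain on C9 and the exocyclic C8=C17 alkene, the imprint of a chair–chair folded polyene closed from C4 to C8.
- Late stage: the C19 acid comes from a C19 silyl ether (deprotection, two-stage oxidation), the C15 palmitate from a C15 ester (reduction, acylation), and the C3 hydroxyl left by the cyclization is removed by Barton–McCombie deoxygenation.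
- Key disconnection: C4–C5 and C9–C10, made in one Lewis-acid cascade from an enantiopure C3–C4 epoxide, the C5=C10 alkene and a C9=C8 allylsilane; ring A closes first, ring B second, and loss of Me3Si leaves C8=C17.
- Precursor: linear assembly from geraniol (C1–C3, C5, C6, C10, C20), a Still–Gennari phosphonate (C4, C18, C19; Sharpless epoxidation sets C3 and C4) and two rounds of methyl acetoacetate dianion alkylation and enol phosphate coupling (C7–C9, C11 and C17 with Me3SiCH2MgCl; C12–C16 with Me2CuLi).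

Key step: step 18

Remark: the target is read as the 15-O-palmitate of (13E)-15-hydroxylabda-8(17),13-dien-19-oic acid, (4S,5R,9S,10R); labdane numbering is used for the carbons of all intermediates, and Ox stands for the (2S,3R)-3-{[(tert-butyldiphenylsilyl)oxy]methyl}-3-methyloxiran-2-yl group (C3, C4, C18, C19).

**Route**

Step 1
Reactants: 1 geraniol
Product: 2 geranyl 4-methoxybenzyl ether
Conditions: NaH, 4-MeOC6H4CH2Cl, n-Bu4NI (cat.), THF/DMF, 0 °C → rt
Reagents that add atoms: 4-methoxybenzyl chloride, COc1ccc(CCl)cc1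
Why: Williamson etherification of the primary allylic alkoxide; the 4-methoxybenzyl ether should survive peracid, base and hydride and can later be removed under neutral oxidative conditions.

Step 2
Reactants: 2 geranyl 4-methoxybenzyl ether
Product: 3 racemic 6,7-epoxygeranyl 4-methoxybenzyl ether
Conditions: mCPBA, NaHCO3, CH2Cl2, −20 → 0 °C
Reagents that add atoms: 3-chloroperoxybenzoic acid, OOC(=O)c1cccc(Cl)c1
Why: Prilezhaev epoxidation should take the remote, more electron-rich C6=C7 alkene in preference to the C2=C3 alkene, which is deactivated by the allylic ether oxygen; the new stereocentre is racemic and is destroyed in step 3.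

Step 3
Reactants: 3 racemic 6,7-epoxygeranyl 4-methoxybenzyl ether
Product: 5 (4E)-6-[(4-methoxybenzyl)oxy]-4-methylhex-4-enal, via diol 4 (not isolated)
Conditions: H5IO6, THF/H2O, 0 °C
Reagents that add atoms: none
Why: Acid hydrolysis of the epoxide to the vicinal diol followed in the same flask by Malaprade glycol cleavage should give the aldehyde and acetone without touching the remaining alkene or the ether.

Step 4
Reactants: 5 (4E)-6-[(4-methoxybenzyl)oxy]-4-methylhex-4-enal; 6 ethyl 2-[bis(2,2,2-trifluoroethoxy)phosphoryl]propanoate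
Product: 7 ethyl (2Z,6E)-8-[(4-methoxybenzyl)oxy]-2,6-dimethylocta-2,6-dienoate
Conditions: KN(SiMe3)2, 18-crown-6, THF, −78 °C
Reagents that add atoms: none
Why: Still–Gennari olefination, in which the trifluoroethyl phosphonate with a dissociated potassium counter-ion eliminates from the kinetic adduct, should give the Z trisubstituted enoate, so that the ester carbon (later C19) is cis to the chain.

Step 5
Reactants: 7 ethyl (2Z,6E)-8-[(4-methoxybenzyl)oxy]-2,6-dimethylocta-2,6-dienoate
Product: 8 (2Z,6E)-8-[(4-methoxybenzyl)oxy]-2,6-dimethylocta-2,6-dien-1-ol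
Conditions: i-Bu2AlH, CH2Cl2, −78 °C
Reagents that add atoms: none
Why: 1,2-Reduction of the conjugated ester by the aluminium hydride at low temperature should give the allylic alcohol with the Z geometry unchanged.

Step 6
Reactants: 8 (2Z,6E)-8-[(4-methoxybenzyl)oxy]-2,6-dimethylocta-2,6-dien-1-ol
Product: 9 [(2R,3S)-3-{(3E)-5-[(4-methoxybenzyl)oxy]-3-methylpent-3-en-1-yl}-2-methyloxiran-2-yl]methanol
Conditions: Ti(OiPr)4 (cat.), D-(−)-diethyl tartrate (cat.), t-BuOOH, 4 Å molecular sieves, CH2Cl2, −20 °C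
Reagents that add atoms: tert-butyl hydroperoxide, CC(C)(C)OO
Why: Sharpless asymmetric epoxidation oxidises only the alkene of the free allylic alcohol, and the D-(−)-tartrate titanium complex should deliver oxygen to the face that gives the (2R,3S)-epoxide (C4 R, C3 S), the cis relation of CH2OH and chain being carried over from the Z alkene.

Step 7
Reactants: 9 [(2R,3S)-3-{(3E)-5-[(4-methoxybenzyl)oxy]-3-methylpent-3-en-1-yl}-2-methyloxiran-2-yl]methanol
Product: 10 tert-butyldiphenylsilyl ether of 9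
Conditions: t-BuPh2SiCl, imidazole, CH2Cl2, 0 °C → rt
Reagents that add atoms: tert-butyl(chloro)diphenylsilane, CC(C)(C)[Si](Cl)(c1ccccc1)c1ccccc1
Why: Silylation of the primary alcohol gives a bulky silyl ether on C19 that should be stable to the organometallic steps and to the Lewis acid of the cascade.

Step 8
Reactants: 10 tert-butyldiphenylsilyl ether of 9
Product: 11 (2E)-3-methyl-5-Ox-pent-2-en-1-ol
Conditions: DDQ, CH2Cl2/pH 7 buffer, 0 °C
Reagents that add atoms: none
Why: Oxidative cleavage of the 4-methoxybenzyl ether by DDQ through the benzylic oxocarbenium ion runs under buffered neutral conditions that should leave the epoxide and the silyl ether alone.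

Step 9
Reactants: 11 (2E)-3-methyl-5-Ox-pent-2-en-1-ol
Product: 13 (2E)-1-bromo-3-methyl-5-Ox-pent-2-ene, via mesylate 12 (not isolated)
Conditions: MsCl, Et3N, THF, −40 °C; then LiBr, −40 → 0 °C
Reagents that add atoms: lithium bromide, [Li+].[Br-]
Why: Mesylation and SN2 displacement by bromide at low temperature should convert the primary allylic alcohol into the bromide without allylic transposition or epoxide opening.

Step 10
Reactants: 13 (2E)-1-bromo-3-methyl-5-Ox-pent-2-ene; 14 methyl acetoacetate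
Product: 15 methyl (6E)-7-methyl-3-oxo-9-Ox-non-6-enoate
Conditions: 14, NaH, then n-BuLi, THF, 0 °C; then 13, 0 °C
Reagents that add atoms: none
Why: The dianion of the β-keto ester is alkylated at its terminal carbon (C7) by the allylic bromide, which is far more electrophilic than the trisubstituted epoxide at 0 °C.

Step 11
Reactants: 15 methyl (6E)-7-methyl-3-oxo-9-Ox-non-6-enoate
Product: 16 methyl (2Z,6E)-3-[(diethoxyphosphoryl)oxy]-7-methyl-9-Ox-nona-2,6-dienoate
Conditions: NaH, Et2O, 0 °C; then ClP(O)(OEt)2, 0 °C → rt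
Reagents that add atoms: diethyl chlorophosphate, CCOP(=O)(Cl)OCC
Why: O-Phosphorylation of the chelated sodium enolate should give the Z enol phosphate, with the phosphate cis to the ester.

Step 12
Reactants: 16 methyl (2Z,6E)-3-[(diethoxyphosphoryl)oxy]-7-methyl-9-Ox-nona-2,6-dienoate
Product: 17 methyl (2Z,6E)-7-methyl-9-Ox-3-[(trimethylsilyl)methyl]nona-2,6-dienoate
Conditions: Me3SiCH2MgCl, Ni(acac)2 (cat.), THF, 0 °C → rt
Reagents that add atoms: (trimethylsilyl)methylmagnesium chloride, C[Si](C)(C)C[Mg]Cl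
Why: Nickel-catalysed Kumada-type coupling of the enol phosphate proceeds with retention of alkene geometry and should place CH2SiMe3 (C17) cis to the ester carbon (C11), which creates the allylsilane with C11 trans to C7.

Step 13
Reactants: 17 methyl (2Z,6E)-7-methyl-9-Ox-3-[(trimethylsilyl)methyl]nona-2,6-dienoate
Product: 18 (2Z,6E)-7-methyl-9-Ox-3-[(trimethylsilyl)methyl]nona-2,6-dien-1-ol
Conditions: i-Bu2AlH, CH2Cl2, −78 °C
Reagents that add atoms: none
Why: 1,2-Reduction of the conjugated ester at −78 °C should give the allylic alcohol under conditions that do not attack the epoxide, the allylsilane or the silyl ether.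

Step 14
Reactants: 18 (2Z,6E)-7-methyl-9-Ox-3-[(trimethylsilyl)methyl]nona-2,6-dien-1-ol
Product: 20 (2Z,6E)-1-bromo-7-methyl-9-Ox-3-[(trimethylsilyl)methyl]nona-2,6-diene, via mesylate 19 (not isolated)
Conditions: MsCl, Et3N, THF, −40 °C; then LiBr, −40 → 0 °C; used at once
Reagents that add atoms: lithium bromide, [Li+].[Br-]
Why: Mesylation and SN2 bromide displacement as in step 9; the bromide, which carries a silyl group γ to the leaving group, is made cold and used without storage.

Step 15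
Reactants: 20 (2Z,6E)-1-bromo-7-methyl-9-Ox-3-[(trimethylsilyl)methyl]nona-2,6-diene; 14 methyl acetoacetate
Product: 21 methyl (6Z,10E)-11-methyl-3-oxo-13-Ox-7-[(trimethylsilyl)methyl]trideca-6,10-dienoate
Conditions: 14, NaH, then n-BuLi, THF, 0 °C; then 20, −78 → 0 °C
Reagents that add atoms: none
Why: A second terminal alkylation of the acetoacetate dianion by the primary allylic bromide should add C12–C15 by direct SN2 displacement, which is faster at low temperature than ionisation of the bromide.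

Step 16
Reactants: 21 methyl (6Z,10E)-11-methyl-3-oxo-13-Ox-7-[(trimethylsilyl)methyl]trideca-6,10-dienoate
Product: 22 methyl (2Z,6Z,10E)-3-[(diethoxyphosphoryl)oxy]-11-methyl-13-Ox-7-[(trimethylsilyl)methyl]trideca-2,6,10-trienoate
Conditions: NaH, Et2O, 0 °C; then ClP(O)(OEt)2, 0 °C → rt
Reagents that add atoms: diethyl chlorophosphate, CCOP(=O)(Cl)OCC
Why: As in step 11, phosphorylation of the chelated sodium enolate should give the Z enol phosphate.

Step 17
Reactants: 22 methyl (2Z,6Z,10E)-3-[(diethoxyphosphoryl)oxy]-11-methyl-13-Ox-7-[(trimethylsilyl)methyl]trideca-2,6,10-trienoate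
Product: 23 methyl (2E,6Z,10E)-3,11-dimethyl-13-Ox-7-[(trimethylsilyl)methyl]trideca-2,6,10-trienoate
Conditions: Me2CuLi (from CuI and MeLi), Et2O, −78 → −45 °C
Reagents that add atoms: lithium dimethylcuprate, [Li+].C[Cu-]C
Why: Conjugate addition–elimination of the Gilman cuprate on the β-phosphoryloxy enoate goes with retention and should give the E enoate (C16 methyl cis to the ester, chain trans), while epoxide and allylsilane do not react with the cuprate at low temperature.

Step 18
Reactants: 23 methyl (2E,6Z,10E)-3,11-dimethyl-13-Ox-7-[(trimethylsilyl)methyl]trideca-2,6,10-trienoate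
Product: 24 methyl (13E)-19-[(tert-butyldiphenylsilyl)oxy]-3β-hydroxylabda-8(17),13-dien-15-oate
Conditions: MeAlCl2, CH2Cl2, −78 °C; then Et3N, aq. NaHCO3
Reagents that add atoms: none
Why: MeAlCl2 binds the epoxide oxygen and the C4–O bond breaks at the tertiary carbon while C5 of the C5=C10 alkene attacks anti to the leaving oxygen (inversion at C4); the tertiary C10 cation is then taken by C9 of the allylsilane and the β-silyl cation at C8 loses Me3Si, so that only the C8=C17 alkene can form. The closest known reaction type is the Lewis-acid epoxy-polyene cyclization ended by an allylsilane. Ring A (C4–C5 bond) and ring B (C9–C10 bond) both close 6-endo through chair transition states in a chair–chair fold. C3 keeps its C–O bond (equatorial 3β-OH) and C4 is fixed by the epoxide, whose CH2OSi group, cis to the chain, becomes the axial 4β carbon C19; C5 and C10 (trans fusion, 5α-H, 10β-CH3) follow from the E geometry of C5=C10, and C9 (9α-H, equatorial side chain) from the allylsilane geometry with C11 trans to C7, the absolute sense of all of them being relayed from the single epoxide enantiomer. The step needs opening at C4 and not at C3, which the tertiary carbon should secure in spite of the inductive pull of the C19 oxygen, and an end after two rings, which the allylsilane and the electron-poor conjugated ester at C13=C14 should secure.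

Step 19
Reactants: 24 methyl (13E)-19-[(tert-butyldiphenylsilyl)oxy]-3β-hydroxylabda-8(17),13-dien-15-oate
Product: 25 3-O-(imidazol-1-ylthiocarbonyl) derivative of 24
Conditions: 1,1'-thiocarbonyldiimidazole, DMAP, toluene, 90 °C
Reagents that add atoms: 1,1'-thiocarbonyldiimidazole, S=C(n1ccnc1)n1ccnc1
Why: Thioacylation of the only free hydroxyl, the hindered equatorial C3–OH, under non-basic conditions that cannot move the neighbouring silyl group should give the radical precursor.

Step 20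
Reactants: 25 3-O-(imidazol-1-ylthiocarbonyl) derivative of 24
Product: 26 methyl (13E)-19-[(tert-butyldiphenylsilyl)oxy]labda-8(17),13-dien-15-oate
Conditions: n-Bu3SnH, AIBN (cat.), toluene, 100 °C
Reagents that add atoms: none
Why: Barton–McCombie deoxygenation: the stannyl radical adds to sulfur, the C3–O bond fragments and the secondary C3 radical is reduced by the tin hydride; C3 becomes a methylene, so no stereocentre is at stake.

Step 21
Reactants: 26 methyl (13E)-19-[(tert-butyldiphenylsilyl)oxy]labda-8(17),13-dien-15-oate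
Product: 27 (13E)-19-[(tert-butyldiphenylsilyl)oxy]labda-8(17),13-dien-15-ol
Conditions: i-Bu2AlH, CH2Cl2, −78 °C
Reagents that add atoms: none
Why: 1,2-Reduction of the conjugated methyl ester should give the primary allylic alcohol at C15 with the 13E alkene intact.

Step 22
Reactants: 27 (13E)-19-[(tert-butyldiphenylsilyl)oxy]labda-8(17),13-dien-15-ol; 28 palmitoyl chloride
Product: 29 (13E)-19-[(tert-butyldiphenylsilyl)oxy]labda-8(17),13-dien-15-yl hexadecanoate
Conditions: pyridine, DMAP (cat.), CH2Cl2, 0 °C → rt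
Reagents that add atoms: none
Why: DMAP-catalysed acylation of the unhindered primary allylic alcohol by the acid chloride.

Step 23
Reactants: 29 (13E)-19-[(tert-butyldiphenylsilyl)oxy]labda-8(17),13-dien-15-yl hexadecanoate
Product: 30 (13E)-19-hydroxylabda-8(17),13-dien-15-yl hexadecanoate
Conditions: n-Bu4NF, AcOH, THF, rt → 45 °C
Reagents that add atoms: none
Why: Fluoride cleavage of the neopentyl silyl ether, buffered with acetic acid so that the palmitate should be neither hydrolysed nor shifted.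

Step 24
Reactants: 30 (13E)-19-hydroxylabda-8(17),13-dien-15-yl hexadecanoate
Product: 31 (13E)-19-oxolabda-8(17),13-dien-15-yl hexadecanoate
Conditions: Dess–Martin periodinane, NaHCO3, CH2Cl2, 0 °C → rt
Reagents that add atoms: none
Why: Dess–Martin oxidation of the neopentyl primary alcohol should stop at the aldehyde, and since C4 is quaternary no epimerisation is possible.

Step 25
Reactants: 31 (13E)-19-oxolabda-8(17),13-dien-15-yl hexadecanoate
Product: 32 (13E)-15-(hexadecanoyloxy)labda-8(17),13-dien-19-oic acid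
Conditions: NaClO2, NaH2PO4, 2-methyl-2-butene, t-BuOH/H2O, rt
Reagents that add atoms: sodium chlorite, [Na+].[O-]Cl=O
Why: Pinnick oxidation of the aldehyde to the acid, with 2-methyl-2-butene as hypochlorite scavenger so that the C8=C17 and C13=C14 alkenes should stay untouched.

**Compound list**

1 | geraniol, (2E)-3,7-dimethylocta-2,6-dien-1-ol | CC(C)=CCC/C(C)=C/CO | starting material
2 | geranyl 4-methoxybenzyl ether, 1-({[(2E)-3,7-dimethylocta-2,6-dien-1-yl]oxy}methyl)-4-methoxybenzene | COc1ccc(COC/C=C(C)/CCC=C(C)C)cc1 | intermediate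
3 | racemic 2-{(3E)-5-[(4-methoxybenzyl)oxy]-3-methylpent-3-en-1-yl}-3,3-dimethyloxirane | COc1ccc(COC/C=C(C)/CCC2OC2(C)C)cc1 | intermediate
4 | racemic (6E)-8-[(4-methoxybenzyl)oxy]-2,6-dimethyloct-6-ene-2,3-diol (not isolated) | COc1ccc(COC/C=C(C)/CCC(O)C(C)(C)O)cc1 | intermediate
5 | (4E)-6-[(4-methoxybenzyl)oxy]-4-methylhex-4-enal | COc1ccc(COC/C=C(C)/CCC=O)cc1 | intermediate
6 | ethyl 2-[bis(2,2,2-trifluoroethoxy)phosphoryl]propanoate | CCOC(=O)C(C)P(=O)(OCC(F)(F)F)OCC(F)(F)F | starting material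
7 | ethyl (2Z,6E)-8-[(4-methoxybenzyl)oxy]-2,6-dimethylocta-2,6-dienoate | CCOC(=O)/C(C)=C\CC/C(C)=C/COCc1ccc(OC)cc1 | intermediate
8 | (2Z,6E)-8-[(4-methoxybenzyl)oxy]-2,6-dimethylocta-2,6-dien-1-ol | OC/C(C)=C\CC/C(C)=C/COCc1ccc(OC)cc1 | intermediate
9 | [(2R,3S)-3-{(3E)-5-[(4-methoxybenzyl)oxy]-3-methylpent-3-en-1-yl}-2-methyloxiran-2-yl]methanol | COc1ccc(COC/C=C(C)/CC[C@@H]2O[C@]2(C)CO)cc1 | intermediate
10 | tert-butyl{[(2R,3S)-3-{(3E)-5-[(4-methoxybenzyl)oxy]-3-methylpent-3-en-1-yl}-2-methyloxiran-2-yl]methoxy}diphenylsilane | COc1ccc(COC/C=C(C)/CC[C@@H]2O[C@]2(C)CO[Si](c3ccccc3)(c3ccccc3)C(C)(C)C)cc1 | intermediate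
11 | (2E)-3-methyl-5-Ox-pent-2-en-1-ol | OC/C=C(C)/CC[C@@H]1O[C@]1(C)CO[Si](c2ccccc2)(c2ccccc2)C(C)(C)C | intermediate
12 | (2E)-3-methyl-5-Ox-pent-2-en-1-yl methanesulfonate (not isolated) | CS(=O)(=O)OC/C=C(C)/CC[C@@H]1O[C@]1(C)CO[Si](c2ccccc2)(c2ccccc2)C(C)(C)C | intermediate
13 | (2E)-1-bromo-3-methyl-5-Ox-pent-2-ene | BrC/C=C(C)/CC[C@@H]1O[C@]1(C)CO[Si](c2ccccc2)(c2ccccc2)C(C)(C)C | intermediate
14 | methyl acetoacetate (methyl 3-oxobutanoate) | CC(=O)CC(=O)OC | starting material
15 | methyl (6E)-7-methyl-3-oxo-9-Ox-non-6-enoate | COC(=O)CC(=O)CC/C=C(C)/CC[C@@H]1O[C@]1(C)CO[Si](c2ccccc2)(c2ccccc2)C(C)(C)C | intermediate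
16 | methyl (2Z,6E)-3-[(diethoxyphosphoryl)oxy]-7-methyl-9-Ox-nona-2,6-dienoate | COC(=O)/C=C(OP(=O)(OCC)OCC)/CC/C=C(C)/CC[C@@H]1O[C@]1(C)CO[Si](c2ccccc2)(c2ccccc2)C(C)(C)C | intermediate
17 | methyl (2Z,6E)-7-methyl-9-Ox-3-[(trimethylsilyl)methyl]nona-2,6-dienoate | COC(=O)/C=C(C[Si](C)(C)C)/CC/C=C(C)/CC[C@@H]1O[C@]1(C)CO[Si](c2ccccc2)(c2ccccc2)C(C)(C)C | intermediate
18 | (2Z,6E)-7-methyl-9-Ox-3-[(trimethylsilyl)methyl]nona-2,6-dien-1-ol | OC/C=C(C[Si](C)(C)C)/CC/C=C(C)/CC[C@@H]1O[C@]1(C)CO[Si](c2ccccc2)(c2ccccc2)C(C)(C)C | intermediate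
19 | (2Z,6E)-7-methyl-9-Ox-3-[(trimethylsilyl)methyl]nona-2,6-dien-1-yl methanesulfonate (not isolated) | CS(=O)(=O)OC/C=C(C[Si](C)(C)C)/CC/C=C(C)/CC[C@@H]1O[C@]1(C)CO[Si](c2ccccc2)(c2ccccc2)C(C)(C)C | intermediate
20 | (2Z,6E)-1-bromo-7-methyl-9-Ox-3-[(trimethylsilyl)methyl]nona-2,6-diene | BrC/C=C(C[Si](C)(C)C)/CC/C=C(C)/CC[C@@H]1O[C@]1(C)CO[Si](c2ccccc2)(c2ccccc2)C(C)(C)C | intermediate
21 | methyl (6Z,10E)-11-methyl-3-oxo-13-Ox-7-[(trimethylsilyl)methyl]trideca-6,10-dienoate | COC(=O)CC(=O)CC/C=C(C[Si](C)(C)C)/CC/C=C(C)/CC[C@@H]1O[C@]1(C)CO[Si](c2ccccc2)(c2ccccc2)C(C)(C)C | intermediate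
22 | methyl (2Z,6Z,10E)-3-[(diethoxyphosphoryl)oxy]-11-methyl-13-Ox-7-[(trimethylsilyl)methyl]trideca-2,6,10-trienoate | COC(=O)/C=C(OP(=O)(OCC)OCC)/CC/C=C(C[Si](C)(C)C)/CC/C=C(C)/CC[C@@H]1O[C@]1(C)CO[Si](c2ccccc2)(c2ccccc2)C(C)(C)C | intermediate
23 | methyl (2E,6Z,10E)-3,11-dimethyl-13-Ox-7-[(trimethylsilyl)methyl]trideca-2,6,10-trienoate (cyclization precursor) | COC(=O)/C=C(C)/CC/C=C(C[Si](C)(C)C)/CC/C=C(C)/CC[C@@H]1O[C@]1(C)CO[Si](c2ccccc2)(c2ccccc2)C(C)(C)C | intermediate
24 | methyl (13E)-19-[(tert-butyldiphenylsilyl)oxy]-3β-hydroxylabda-8(17),13-dien-15-oate (5α-H, 9α-H, 10β-CH3, C19 on the axial 4β bond) | C=C1CC[C@@H]2[C@](C)(CC[C@H](O)[C@]2(C)CO[Si](c3ccccc3)(c3ccccc3)C(C)(C)C)[C@H]1CC/C(C)=C/C(=O)OC | intermediate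
25 | methyl (13E)-19-[(tert-butyldiphenylsilyl)oxy]-3β-[(1H-imidazol-1-ylcarbonothioyl)oxy]labda-8(17),13-dien-15-oate | C=C1CC[C@@H]2[C@](C)(CC[C@H](OC(=S)n3ccnc3)[C@]2(C)CO[Si](c4ccccc4)(c4ccccc4)C(C)(C)C)[C@H]1CC/C(C)=C/C(=O)OC | intermediate
26 | methyl (13E)-19-[(tert-butyldiphenylsilyl)oxy]labda-8(17),13-dien-15-oate | C=C1CC[C@@H]2[C@](C)(CCC[C@]2(C)CO[Si](c3ccccc3)(c3ccccc3)C(C)(C)C)[C@H]1CC/C(C)=C/C(=O)OC | intermediate
27 | (13E)-19-[(tert-butyldiphenylsilyl)oxy]labda-8(17),13-dien-15-ol | C=C1CC[C@@H]2[C@](C)(CCC[C@]2(C)CO[Si](c3ccccc3)(c3ccccc3)C(C)(C)C)[C@H]1CC/C(C)=C/CO | intermediate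
28 | palmitoyl chloride (hexadecanoyl chloride) | CCCCCCCCCCCCCCCC(=O)Cl | starting material
29 | (13E)-19-[(tert-butyldiphenylsilyl)oxy]labda-8(17),13-dien-15-yl hexadecanoate | C=C1CC[C@@H]2[C@](C)(CCC[C@]2(C)CO[Si](c3ccccc3)(c3ccccc3)C(C)(C)C)[C@H]1CC/C(C)=C/COC(=O)CCCCCCCCCCCCCCC | intermediate
30 | (13E)-19-hydroxylabda-8(17),13-dien-15-yl hexadecanoate | C=C1CC[C@@H]2[C@](C)(CCC[C@]2(C)CO)[C@H]1CC/C(C)=C/COC(=O)CCCCCCCCCCCCCCC | intermediate
31 | (13E)-19-oxolabda-8(17),13-dien-15-yl hexadecanoate | C=C1CC[C@@H]2[C@](C)(CCC[C@]2(C)C=O)[C@H]1CC/C(C)=C/COC(=O)CCCCCCCCCCCCCCC | intermediate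
32 | (4S,5R,9S,10R,13E)-15-(hexadecanoyloxy)labda-8(17),13-dien-19-oic acid | C=C1CC[C@@H]2[C@](C)(CCC[C@]2(C)C(=O)O)[C@H]1CC/C(C)=C/COC(=O)CCCCCCCCCCCCCCC | target

**Step count and risks**

Total steps: 25. Longest linear sequence: 25 steps (geraniol 1 to target 32; the route is fully linear).

Steps most likely to fail:

1. Step 18 (the cascade). The ester carbonyl and the silyl ether oxygens compete with the epoxide for the Lewis acid, and the C19 oxygen slows ionisation at C4. The complexed epoxide may then rearrange by hydride shift to a C3 ketone, the allylsilane may be protodesilylated, or the cascade may end after ring A by proton loss. The fallback reshapes the substrate so that it holds no carbonyl group. It sets out from 23: i-Bu2AlH (CH2Cl2, −78 °C) would give the trienol F1, and t-BuMe2SiCl with imidazole would give its tert-butyldimethylsilyl ether F2. The all-ether substrate would be cyclised with MeAlCl2 (CH2Cl2, −78 °C) to the bicyclic 3β-alcohol F3. This would be thioacylated as in step 19 to the imidazolylthiocarbonyl derivative F4 and reduced with n-Bu3SnH and AIBN to the 3-deoxy bis-silyl ether F5. Pyridinium p-toluenesulfonate in MeOH would then cleave only the primary allylic tert-butyldimethylsilyl ether, and the route is rejoined at 27.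

2. Step 15 (with the bromide made in step 14). The allylic bromide 20 carries a silyl group γ to the leaving group, so ionisation helped by silicon and loss of Me3SiBr to a 1,3-diene, or SN2′ attack, may compete with direct displacement by the dianion. The fallback brings in silicon last, so that no allylic halide carries a silyl group. It sets out from 16: i-Bu2AlH (CH2Cl2, −78 °C) would reduce the ester to the phosphoryloxy allylic alcohol F6, and an Appel reaction (CBr4, PPh3, CH2Cl2, 0 °C) would give the bromide F7. Alkylation of the dianion of 14 would give the β-keto ester F8, and NaH with ClP(O)(OEt)2 the bis(enol phosphate) F9. Me2CuLi at −78 °C would exchange only the ester-conjugated phosphate and give the E enoate F10. Kumada coupling of the remaining simple enol phosphate with Me3SiCH2MgCl and Ni(acac)2 would then install the allylsilane, and the route is rejoined at 23.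

3. Step 12. The Grignard reagent or its magnesium halide may open the trisubstituted epoxide during the long coupling, and the alkene geometry may erode at the nickel stage. The fallback changes the electrophile and the organometallic partner. It sets out from 15: NaH and PhN(SO2CF3)2 (THF, 0 °C) would give, through the same chelated sodium enolate, the Z enol triflate F11. Negishi coupling with Me3SiCH2ZnCl (from the Grignard reagent and ZnCl2) and Pd(PPh3)4 in THF, a reagent that attacks neither epoxides nor esters, would give the allylsilane ester, and the route is rejoined at 17.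

Further compounds
F1 | step 18 | (2E,6Z,10E)-3,11-dimethyl-13-Ox-7-[(trimethylsilyl)methyl]trideca-2,6,10-trien-1-ol | OC/C=C(C)/CC/C=C(C[Si](C)(C)C)/CC/C=C(C)/CC[C@@H]1O[C@]1(C)CO[Si](c2ccccc2)(c2ccccc2)C(C)(C)C
F2 | step 18 | tert-butyldimethylsilyl ether of F1 | CC(C)(C)[Si](C)(C)OC/C=C(C)/CC/C=C(C[Si](C)(C)C)/CC/C=C(C)/CC[C@@H]1O[C@]1(C)CO[Si](c2ccccc2)(c2ccccc2)C(C)(C)C
F3 | step 18 | (13E)-15-[(tert-butyldimethylsilyl)oxy]-19-[(tert-butyldiphenylsilyl)oxy]labda-8(17),13-dien-3β-ol | C=C1CC[C@@H]2[C@](C)(CC[C@H](O)[C@]2(C)CO[Si](c3ccccc3)(c3ccccc3)C(C)(C)C)[C@H]1CC/C(C)=C/CO[Si](C)(C)C(C)(C)C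
F4 | step 18 | 3-O-(imidazol-1-ylthiocarbonyl) derivative of F3 | C=C1CC[C@@H]2[C@](C)(CC[C@H](OC(=S)n3ccnc3)[C@]2(C)CO[Si](c4ccccc4)(c4ccccc4)C(C)(C)C)[C@H]1CC/C(C)=C/CO[Si](C)(C)C(C)(C)C
F5 | step 18 | (13E)-15-[(tert-butyldimethylsilyl)oxy]-19-[(tert-butyldiphenylsilyl)oxy]labda-8(17),13-diene | C=C1CC[C@@H]2[C@](C)(CCC[C@]2(C)CO[Si](c3ccccc3)(c3ccccc3)C(C)(C)C)[C@H]1CC/C(C)=C/CO[Si](C)(C)C(C)(C)C
F6 | step 15 | diethyl (2Z,6E)-1-hydroxy-7-methyl-9-Ox-nona-2,6-dien-3-yl phosphate | OC/C=C(OP(=O)(OCC)OCC)/CC/C=C(C)/CC[C@@H]1O[C@]1(C)CO[Si](c2ccccc2)(c2ccccc2)C(C)(C)C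
F7 | step 15 | (2Z,6E)-1-bromo-7-methyl-9-Ox-nona-2,6-dien-3-yl diethyl phosphate | BrC/C=C(OP(=O)(OCC)OCC)/CC/C=C(C)/CC[C@@H]1O[C@]1(C)CO[Si](c2ccccc2)(c2ccccc2)C(C)(C)C
F8 | step 15 | methyl (6Z,10E)-7-[(diethoxyphosphoryl)oxy]-11-methyl-3-oxo-13-Ox-trideca-6,10-dienoate | COC(=O)CC(=O)CC/C=C(OP(=O)(OCC)OCC)/CC/C=C(C)/CC[C@@H]1O[C@]1(C)CO[Si](c2ccccc2)(c2ccccc2)C(C)(C)C
F9 | step 15 | methyl (2Z,6Z,10E)-3,7-bis[(diethoxyphosphoryl)oxy]-11-methyl-13-Ox-trideca-2,6,10-trienoate | COC(=O)/C=C(OP(=O)(OCC)OCC)/CC/C=C(OP(=O)(OCC)OCC)/CC/C=C(C)/CC[C@@H]1O[C@]1(C)CO[Si](c2ccccc2)(c2ccccc2)C(C)(C)C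
F10 | step 15 | methyl (2E,6Z,10E)-7-[(diethoxyphosphoryl)oxy]-3,11-dimethyl-13-Ox-trideca-2,6,10-trienoate | COC(=O)/C=C(C)/CC/C=C(OP(=O)(OCC)OCC)/CC/C=C(C)/CC[C@@H]1O[C@]1(C)CO[Si](c2ccccc2)(c2ccccc2)C(C)(C)C
F11 | step 12 | methyl (2Z,6E)-7-methyl-9-Ox-3-{[(trifluoromethyl)sulfonyl]oxy}nona-2,6-dienoate | COC(=O)/C=C(OS(=O)(=O)C(F)(F)F)/CC/C=C(C)/CC[C@@H]1O[C@]1(C)CO[Si](c2ccccc2)(c2ccccc2)C(C)(C)C
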